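(The runs are simulated on assumed constants.)

An easy step first: a first-order decay is a straight line in the logarithm, so take the substrate readings of the noon run and look.

| flask | substrate | reagent in the second phase | remark | time | volume of the second phase over the first |
|---|---|---|---|---|---|
| noon | 0.10 M | 3 equiv | run made earlier |  |  |
| flask | 0.050 M | 3.00 equiv |  | 40 min | 0.25 |

noon run (percent of the substrate charged)

| time / min | target / % | substrate / % |
|---|---|---|
| 0.667 | 3 | 89 |
| 1.33 | 16 | 77 |
| 2.50 | 33 | 47 |
| 4.00 | 47 | 30 |
| 8.00 | 63 | 7 |

(each reading ± 2 percentage points)

- in the second phase: reagent in the second phase; everything else is in the first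
- charges count per volume of the first phase; a concentration in a rate is the amount of a species over the volume of its own phase; every rate counts per litre of the first phase
- the analysis behind the earlier runs scatters by 2 percentage points, standard deviation
- the earlier runs hold the two phases in the same ratio of volumes as the flask asked about
- what has gone from substrate into another species counts as reacted, even if it can come back

- target at 40 min, in percent of the substrate charged
- part of the substrate charged that has reacted at 40 min

*What order does the substrate show?* From 77% at 1.33 min to 7% at 8.00 min it falls with a constant of 0.360 min⁻¹, and the readings between lie near that line. With the reagent charged at 3 equiv, I take its concentration as steady and folded into that constant: a pseudo-first-order decay.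

*What does the flask change?* It has half the noon concentrations of substrate and reagent. If the rate is first order in the reagent, my constant for the flask is 0.180 min⁻¹, a half-life of 3.85 min, and 99.9% has reacted at 40 min.

*And the yield?* I use the yield on conversion, the target formed per substrate reacted: 0.677 at 8.00 min of the noon run. It reads 0.696 at 1.33 min and 0.671 at 4.00 min. Multiplied by my conversion, it gives 67.6% of target.

*But the first reading gives 0.273, and the noon run stops at 8.00 min. Why trust it at 40 min?* That first ratio rests on 3% of target against a scatter of 2 percentage points, while the later ratios, with 0.623 at 2.50 min among them, stay near each other as the substrate reading falls from 77% to 7%. Any slow loss of target after 8.00 min is unseen, and that is my risk.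

The forecast gives 68% of target and 99% reacted, a lower conversion than mine, and argues that “selectivity holds while substrate drops tenfold”.

The flask gives 67.8% of target with 98.1% reacted.

    reagent in the reaction phase ⇌ reagent in the second phase, rate k1*([reagent in the reaction phase] - [reagent in the second phase]/K1) per volume of the first phase (partition coefficient = 6.30, kL = 0.410 min⁻¹)
    substrate + reagent in the reaction phase → target (k = 4.20 M⁻¹ min⁻¹)
    substrate + target → side product (k = 0.640 M⁻¹ min⁻¹)
    substrate ⇌ dormant form (K = 2.10, k = 0.0790 min⁻¹)
    reagent in the reaction phase + target → over-reaction product (k = 0.0700 M⁻¹ min⁻¹)

In this flask target stands at 63.8% after 20.0 min, 67.4% after 80.0 min and 34.2% after 400 min. The ratio read at noon, 0.677, put on the 98.1% reacted in this flask, gives 66.4% of target, and the flask's own ratio at 40 min is 0.691. A neighbouring flask with 0.12 M of substrate, at the same equivalents and time, gives 62.4% of target on 99.5% reacted, a ratio of 0.627, lower than that of this flask, with 14.2% of side product.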